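**Retrosynthetic overview**
- The target is the (Z)-sinapyl half-ester of 3-hydroxy-3-methylglutaric acid. The strategy rests on glutarate C3, an acyclic tertiary carbinol (R) carrying CH3, OH and two CH2C(=O) arms that differ only as free acid and ester.
- Last skeletal C–O bond: ester between half-ester 15 and (Z)-allylic alcohol 19 (Mitsunobu). The acid arm is carried as a base-labile 2-(arylsulfonyl)ethyl ester and the phenol as a silyl ether. They are removed in that order, the second with buffered fluoride, so that no 4-oxidocinnamyl ester (which would expel the carboxylate as a quinone methide) is ever present.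
- The arms of 15 are told apart by oxidation level in diol 8: the free CH2CH2OH becomes the future acid arm, the CH2CH2OBn end becomes the sinapyl ester arm.
- The C3–O bond comes from epoxide 7, made by asymmetric epoxidation of allylic alcohol 6 and opened by hydride at C2. Alcohol 6 comes from but-3-yn-1-ol by methylalumination and hydroxymethylation.
- Ring order: the oxirane (step 3) is the only ring formed and is opened in step 4; the arene is bought.

Key step: step 3

Remark: L-(+)-diethyl tartrate is taken to deliver oxygen to the same alkene face as with geraniol, giving the 2S,3S epoxide; with the arm assignment above this corresponds to R at C3 of the target.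

**Route**

Step 1
Reactants: 1 but-3-yn-1-ol; 2 benzyl bromide
Product: 3 4-(benzyloxy)but-1-yne
Conditions: NaH (1.05 equiv), n-Bu4NI (cat.), THF, 0 °C → rt
Reagents that add atoms: none
Why: Williamson ether synthesis; the hydroxyl is far more acidic than the alkyne C–H, so only the alkoxide forms and is benzylated by SN2.

Step 2
Reactants: 3 4-(benzyloxy)but-1-yne
Product: 6 (2E)-5-(benzyloxy)-3-methylpent-2-en-1-ol, via alkenyldimethylalane 4 (not isolated), via lithium alkenylaluminate 5 (not isolated)
Conditions: Al(CH3)3 (2.5 equiv), (C5H5)2ZrCl2 (0.25 equiv), CH2Cl2, 0 °C → rt; volatiles removed; n-C4H9Li (1.0 equiv), THF–hexane, −78 → 0 °C; (CH2O)n (3 equiv), 0 °C → rt; aq. KNaC4H4O6 work-up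
Reagents that add atoms: trimethylaluminium C[Al](C)C; paraformaldehyde (as formaldehyde) C=O
Why: Negishi zirconium-catalysed methylalumination adds CH3 and Al syn across the terminal alkyne with Al at the terminus, and the derived alanate is hydroxymethylated with retention, so CH2OH and CH3 end up cis (E alkene); the same reaction type turns terminal alkynes into (E)-3-methylalk-2-en-1-ols.

Step 3
Reactants: 6 (2E)-5-(benzyloxy)-3-methylpent-2-en-1-ol
Product: 7 [(2S,3S)-3-[2-(benzyloxy)ethyl]-3-methyloxiran-2-yl]methanol
Conditions: Ti(OCH(CH3)2)4 (0.10 equiv), L-(+)-diethyl tartrate (0.12 equiv), tert-butyl hydroperoxide (2 equiv, anhydrous), powdered 4 Å molecular sieves, CH2Cl2, −20 °C; aq. tartaric acid/FeSO4 work-up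
Reagents that add atoms: tert-butyl hydroperoxide CC(C)(C)OO
Why: Katsuki–Sharpless asymmetric epoxidation: the allylic alkoxide of 6 and the hydroperoxide bind one titanium of the tartrate-bridged dimer, and the distal peroxide oxygen is passed to the alkene in a concerted step. The closest known case is the epoxidation of geraniol, an (E)-3,3-disubstituted allylic alcohol with CH3 cis to the carbinol carbon. The oxirane closes by simultaneous formation of C2–O and C3–O from one oxygen (oxygen-atom transfer, formally 3-exo-tet at the peroxide O–O bond). C2 and C3 are set together: the L-(+)-tartrate selects the alkene face (2S,3S by analogy with geraniol), and the E geometry from step 2 fixes their relative configuration because the addition is suprafacial. The step needs high enantiofacial selectivity and no uncatalysed background reaction; the free allylic hydroxyl as the only titanium-binding group (the benzyl ether is inert), the small cis substituent (CH3), the sieves and the low temperature should secure this.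

Step 4
Reactants: 7 [(2S,3S)-3-[2-(benzyloxy)ethyl]-3-methyloxiran-2-yl]methanol
Product: 8 (3R)-5-(benzyloxy)-3-methylpentane-1,3-diol
Conditions: NaAlH2(OCH2CH2OCH3)2 (3 equiv), THF, 0 °C → rt; aq. KNaC4H4O6 work-up
Reagents that add atoms: none
Why: Regioselective reductive opening of a 2,3-epoxy alcohol: the C1 alkoxide binds aluminium and delivers hydride internally to the secondary C2 (SN2), not to the quaternary C3, so the C3–O bond and its configuration are kept as the tertiary alcohol (the descriptor becomes R only because the ranking of the arms changes).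

Step 5
Reactants: 8 (3R)-5-(benzyloxy)-3-methylpentane-1,3-diol
Product: 10 (3S)-5-(benzyloxy)-3-hydroxy-3-methylpentanoic acid, via hydroxy aldehyde 9 (not isolated)
Conditions: TEMPO (0.2 equiv), PhI(OAc)2 (2.2 equiv), CH3CN–H2O (1:1), rt; Na2S2O3 quench
Reagents that add atoms: water O
Why: Oxoammonium-mediated (TEMPO/PhI(OAc)2) oxidation of a primary alcohol to the acid through the aldehyde hydrate; the tertiary alcohol cannot be oxidised and the benzyl ether is inert under these conditions.

Step 6
Reactants: 10 (3S)-5-(benzyloxy)-3-hydroxy-3-methylpentanoic acid; 11 2-(4-methylbenzenesulfonyl)ethan-1-ol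
Product: 12 2-(4-methylbenzenesulfonyl)ethyl (3S)-5-(benzyloxy)-3-hydroxy-3-methylpentanoate
Conditions: N,N'-dicyclohexylcarbodiimide (1.2 equiv), 4-(dimethylamino)pyridine (0.1 equiv), CH2Cl2, 0 °C → rt
Reagents that add atoms: none
Why: Steglich esterification; the primary alcohol 11 takes the acyl group far faster than the hindered tertiary hydroxyl, and the 2-(arylsulfonyl)ethyl ester survives hydrogenolysis, oxidation and Mitsunobu conditions yet can later be removed without fluoride or acid.

Step 7
Reactants: 12 2-(4-methylbenzenesulfonyl)ethyl (3S)-5-(benzyloxy)-3-hydroxy-3-methylpentanoate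
Product: 13 2-(4-methylbenzenesulfonyl)ethyl (3S)-3,5-dihydroxy-3-methylpentanoate
Conditions: H2 (1 atm), 10% Pd/C, EtOAc, rt; filtered, concentrated cold and used at once without chromatography
Reagents that add atoms: none
Why: Neutral hydrogenolysis of the benzyl ether; the sulfone and the ester are untouched, and the δ-hydroxy ester is taken on crude so that it has no time to lactonise.

Step 8
Reactants: 13 2-(4-methylbenzenesulfonyl)ethyl (3S)-3,5-dihydroxy-3-methylpentanoate
Product: 15 (3S)-3-hydroxy-3-methyl-5-[2-(4-methylbenzenesulfonyl)ethoxy]-5-oxopentanoic acid, via aldehyde ester 14 (not isolated)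
Conditions: TEMPO (0.2 equiv), PhI(OAc)2 (2.5 equiv), CH3CN–H2O (1:1), 0 °C → rt; Na2S2O3 quench
Reagents that add atoms: water O
Why: The same TEMPO/PhI(OAc)2 oxidation converts the newly freed primary alcohol into the second carboxyl group, giving a glutarate whose two ends are now an ester and a free acid.

Step 9
Reactants: 16 syringaldehyde (4-hydroxy-3,5-dimethoxybenzaldehyde)
Product: 17 4-[(tert-butyldimethylsilyl)oxy]-3,5-dimethoxybenzaldehyde
Conditions: tert-butyl(chloro)dimethylsilane (1.2 equiv), imidazole (2.5 equiv), DMF, rt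
Reagents that add atoms: tert-butyl(chloro)dimethylsilane CC(C)(C)[Si](C)(C)Cl
Why: Standard imidazole-promoted silylation of a phenol; the aldehyde is unaffected.

Step 10
Reactants: 17 4-[(tert-butyldimethylsilyl)oxy]-3,5-dimethoxybenzaldehyde
Product: 18 methyl (2Z)-3-{4-[(tert-butyldimethylsilyl)oxy]-3,5-dimethoxyphenyl}prop-2-enoate
Conditions: (CF3CH2O)2P(O)CH2CO2CH3 (1.2 equiv), KN(Si(CH3)3)2 (1.2 equiv), 18-crown-6 (3 equiv), THF, −78 °C
Reagents that add atoms: methyl bis(2,2,2-trifluoroethyl)phosphonoacetate COC(=O)CP(=O)(OCC(F)(F)F)OCC(F)(F)F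
Why: Still–Gennari olefination; the electron-poor trifluoroethyl phosphonate with a dissociated potassium counter-ion eliminates quickly from the kinetically formed adduct and should give the (Z)-cinnamate from an aromatic aldehyde.

Step 11
Reactants: 18 methyl (2Z)-3-{4-[(tert-butyldimethylsilyl)oxy]-3,5-dimethoxyphenyl}prop-2-enoate
Product: 19 (2Z)-3-{4-[(tert-butyldimethylsilyl)oxy]-3,5-dimethoxyphenyl}prop-2-en-1-ol
Conditions: ((CH3)2CHCH2)2AlH (2.5 equiv), CH2Cl2, −78 °C; aq. KNaC4H4O6 work-up; light excluded
Reagents that add atoms: none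
Why: 1,2-Reduction of an enoate to the allylic alcohol by a dialkylaluminium hydride at low temperature, which keeps the Z geometry and the aryl silyl ether.

Step 12
Reactants: 15 (3S)-3-hydroxy-3-methyl-5-[2-(4-methylbenzenesulfonyl)ethoxy]-5-oxopentanoic acid; 19 (2Z)-3-{4-[(tert-butyldimethylsilyl)oxy]-3,5-dimethoxyphenyl}prop-2-en-1-ol
Product: 20 1-[(2Z)-3-{4-[(tert-butyldimethylsilyl)oxy]-3,5-dimethoxyphenyl}prop-2-en-1-yl] 5-[2-(4-methylbenzenesulfonyl)ethyl] (3S)-3-hydroxy-3-methylpentanedioate
Conditions: PPh3 (1.3 equiv), diisopropyl azodicarboxylate (1.3 equiv, added last), THF, 0 °C; light excluded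
Reagents that add atoms: none
Why: Mitsunobu esterification; only the primary allylic alcohol is converted into an oxyphosphonium ion (the tertiary hydroxyl cannot be), and the carboxylate displaces it by SN2 at CH2, so neither the alkene geometry nor C3 is involved.

Step 13
Reactants: 20 the mixed diester from step 12
Product: 21 (3R)-5-{[(2Z)-3-{4-[(tert-butyldimethylsilyl)oxy]-3,5-dimethoxyphenyl}prop-2-en-1-yl]oxy}-3-hydroxy-3-methyl-5-oxopentanoic acid
Conditions: DBU (2 equiv), CH2Cl2, 0 °C → rt; pH 4 citrate buffer work-up
Reagents that add atoms: none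
Why: β-Elimination (E1cB) of the 2-(arylsulfonyl)ethyl ester by an amidine base releases the carboxylate and an aryl vinyl sulfone; the phenol is still silylated, so no phenoxide can form, and the allylic ester has no comparably acidic C–H.

Step 14
Reactants: 21 the silyl-protected half-ester from step 13
Product: 22 (3R)-3-hydroxy-5-{[(2Z)-3-(4-hydroxy-3,5-dimethoxyphenyl)prop-2-en-1-yl]oxy}-3-methyl-5-oxopentanoic acid (target)
Conditions: n-Bu4NF (1.2 equiv), CH3CO2H (1.5 equiv), THF, 0 °C; pH 4 buffer work-up
Reagents that add atoms: none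
Why: Fluoride cleavage of an aryl silyl ether; the acetic acid buffer keeps the liberated phenol protonated, so the 1,8-elimination of carboxylate that a free 4-oxidocinnamyl ester would undergo is avoided, and the Z ester and the tertiary carbinol are untouched.

**Compound list**
1 | but-3-yn-1-ol | C#CCCO | starting material
2 | benzyl bromide | BrCc1ccccc1 | starting material
3 | 4-(benzyloxy)but-1-yne | C#CCCOCc1ccccc1 | intermediate
4 | (E)-[4-(benzyloxy)-2-methylbut-1-en-1-yl]dimethylalane | C[Al](C)/C=C(\C)CCOCc1ccccc1 | intermediate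
5 | lithium (E)-[4-(benzyloxy)-2-methylbut-1-en-1-yl](butyl)dimethylaluminate | [Li+].CCCC[Al-](C)(C)/C=C(\C)CCOCc1ccccc1 | intermediate
6 | (2E)-5-(benzyloxy)-3-methylpent-2-en-1-ol | OC/C=C(\C)CCOCc1ccccc1 | intermediate
7 | [(2S,3S)-3-[2-(benzyloxy)ethyl]-3-methyloxiran-2-yl]methanol | OC[C@@H]1O[C@@]1(C)CCOCc1ccccc1 | intermediate
8 | (3R)-5-(benzyloxy)-3-methylpentane-1,3-diol | C[C@@](O)(CCO)CCOCc1ccccc1 | intermediate
9 | (3S)-5-(benzyloxy)-3-hydroxy-3-methylpentanal | C[C@@](O)(CC=O)CCOCc1ccccc1 | intermediate
10 | (3S)-5-(benzyloxy)-3-hydroxy-3-methylpentanoic acid | C[C@@](O)(CC(=O)O)CCOCc1ccccc1 | intermediate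
11 | 2-(4-methylbenzenesulfonyl)ethan-1-ol | Cc1ccc(cc1)S(=O)(=O)CCO | starting material
12 | 2-(4-methylbenzenesulfonyl)ethyl (3S)-5-(benzyloxy)-3-hydroxy-3-methylpentanoate | C[C@@](O)(CC(=O)OCCS(=O)(=O)c1ccc(C)cc1)CCOCc1ccccc1 | intermediate
13 | 2-(4-methylbenzenesulfonyl)ethyl (3S)-3,5-dihydroxy-3-methylpentanoate | C[C@@](O)(CC(=O)OCCS(=O)(=O)c1ccc(C)cc1)CCO | intermediate
14 | 2-(4-methylbenzenesulfonyl)ethyl (3S)-3-hydroxy-3-methyl-5-oxopentanoate | C[C@@](O)(CC(=O)OCCS(=O)(=O)c1ccc(C)cc1)CC=O | intermediate
15 | (3S)-3-hydroxy-3-methyl-5-[2-(4-methylbenzenesulfonyl)ethoxy]-5-oxopentanoic acid | C[C@@](O)(CC(=O)OCCS(=O)(=O)c1ccc(C)cc1)CC(=O)O | intermediate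
16 | syringaldehyde (4-hydroxy-3,5-dimethoxybenzaldehyde) | COc1cc(C=O)cc(OC)c1O | starting material
17 | 4-[(tert-butyldimethylsilyl)oxy]-3,5-dimethoxybenzaldehyde | COc1cc(C=O)cc(OC)c1O[Si](C)(C)C(C)(C)C | intermediate
18 | methyl (2Z)-3-{4-[(tert-butyldimethylsilyl)oxy]-3,5-dimethoxyphenyl}prop-2-enoate | COC(=O)/C=C\c1cc(OC)c(O[Si](C)(C)C(C)(C)C)c(OC)c1 | intermediate
19 | (2Z)-3-{4-[(tert-butyldimethylsilyl)oxy]-3,5-dimethoxyphenyl}prop-2-en-1-ol | OC/C=C\c1cc(OC)c(O[Si](C)(C)C(C)(C)C)c(OC)c1 | intermediate
20 | 1-[(2Z)-3-{4-[(tert-butyldimethylsilyl)oxy]-3,5-dimethoxyphenyl}prop-2-en-1-yl] 5-[2-(4-methylbenzenesulfonyl)ethyl] (3S)-3-hydroxy-3-methylpentanedioate | C[C@@](O)(CC(=O)OCCS(=O)(=O)c1ccc(C)cc1)CC(=O)OC/C=C\c1cc(OC)c(O[Si](C)(C)C(C)(C)C)c(OC)c1 | intermediate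
21 | (3R)-5-{[(2Z)-3-{4-[(tert-butyldimethylsilyl)oxy]-3,5-dimethoxyphenyl}prop-2-en-1-yl]oxy}-3-hydroxy-3-methyl-5-oxopentanoic acid | C[C@@](O)(CC(=O)O)CC(=O)OC/C=C\c1cc(OC)c(O[Si](C)(C)C(C)(C)C)c(OC)c1 | intermediate
22 | (3R)-3-hydroxy-5-{[(2Z)-3-(4-hydroxy-3,5-dimethoxyphenyl)prop-2-en-1-yl]oxy}-3-methyl-5-oxopentanoic acid | C[C@@](O)(CC(=O)O)CC(=O)OC/C=C\c1cc(OC)c(O)c(OC)c1 | target

**Step count**
Total: 14 steps. Longest linear sequence: 11 steps (steps 1–8, 12, 13, 14, from but-3-yn-1-ol); steps 9–11 build the side fragment.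

**Steps most likely to fail**

Step 7 (with the hand-over to step 8). The freed primary hydroxyl may attack the ester carbonyl of the same molecule (δ-lactonisation with loss of the sulfonylethanol), which would destroy the protection of the future acid arm. The fallback sets out from 12 and comes back at 15. Compound 12 is treated with an excess of 4-acetamido-2,2,6,6-tetramethyl-1-oxopiperidinium tetrafluoroborate in wet CH3CN at rt. Hydride abstraction at the benzylic CH2 cleaves the ether to benzaldehyde, and the primary alcohol released is oxidised on to the acid by the same oxidant in the same flask, so the δ-hydroxy ester never accumulates. This fallback makes no compound outside the list (F0).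

Step 12. The electron-rich allylic oxyphosphonium ion may ionise before it is displaced, which would cause Z to E isomerisation or allylic transposition; the β-hydroxy acid may also be activated at its own carboxyl. The fallback sets out from 15 and 19 and comes back at 20. The carboxyl is activated instead of the alcohol: N,N'-dicyclohexylcarbodiimide and catalytic 4-(dimethylamino)pyridine in CH2Cl2 at 0 °C (Steglich esterification), with the alcohol 19 in slight excess. The allylic C–O bond is never broken, so the alkene geometry cannot change, and the hindered tertiary hydroxyl should not compete with the primary alcohol. This fallback makes no compound outside the list (F0).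

Step 10. Addition of the phosphonate anion to this electron-rich, slowly reacting aldehyde may become reversible, which would erode the Z selectivity on which the alkene geometry of the target depends. The fallback sets out from 17 and comes back at 19. Corey–Fuchs homologation (CBr4, PPh3, CH2Cl2, 0 °C) gives the dibromoalkene tert-butyl[4-(2,2-dibromoethenyl)-2,6-dimethoxyphenoxy]dimethylsilane F1. Treatment with n-C4H9Li (2.2 equiv, THF, −78 °C) gives the lithium acetylide {4-[(tert-butyldimethylsilyl)oxy]-3,5-dimethoxyphenyl}ethynyllithium F2 (not isolated), which is trapped with paraformaldehyde to give the propargylic alcohol 3-{4-[(tert-butyldimethylsilyl)oxy]-3,5-dimethoxyphenyl}prop-2-yn-1-ol F3. Semihydrogenation (H2, Pd/CaCO3 poisoned with Pb(OAc)2, quinoline, EtOAc) adds hydrogen cis and gives 19.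

**Further compounds**
F0 | step 7 | none | none
F0 | step 12 | none | none
F1 | step 10 | tert-butyl[4-(2,2-dibromoethenyl)-2,6-dimethoxyphenoxy]dimethylsilane | COc1cc(C=C(Br)Br)cc(OC)c1O[Si](C)(C)C(C)(C)C
F2 | step 10 | {4-[(tert-butyldimethylsilyl)oxy]-3,5-dimethoxyphenyl}ethynyllithium | [Li]C#Cc1cc(OC)c(O[Si](C)(C)C(C)(C)C)c(OC)c1
F3 | step 10 | 3-{4-[(tert-butyldimethylsilyl)oxy]-3,5-dimethoxyphenyl}prop-2-yn-1-ol | OCC#Cc1cc(OC)c(O[Si](C)(C)C(C)(C)C)c(OC)c1
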